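Count time in lifetimes, not minutes: the target curve of the amber flask bends, and the bend carries its own clock.

- amber: substrate 0.14 M; the very flask that is asked about, followed so far
- flask: substrate 0.14 M; time 25 min

- amber (time / min: target / %, intermediate B / %): 0.667: 2.6, 0.4; 1.00: 2.8, 0.1; 2.00: 6.1, 0; 4.00: 10.5, 0.4; 8.00: 17.9, 2.5

(readings scatter by 0.5 percentage points)

- how much target the flask holds at 25 min, in percent of the substrate charged
- how much intermediate B the flask holds at 25 min, in percent of the substrate charged

- the numbers in the tables scatter by 0.5 percentage points (one standard deviation)
- steps under discussion: substrate -> target; substrate -> intermediate A; intermediate A <-> intermediate B; target -> over-reaction product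

Take substrate loss and target loss as first order, and let L be their two rate constants added. Early on, target divided by time t falls as exp(−Lt/2), so compare the amber readings at 2.00 min and 8.00 min: L reads 0.103 min⁻¹, with all their scatter. Put that back into the first slope, 0.0305 min⁻¹ of the charge, and the estimate of the starting rate v of target rises to 0.0338 min⁻¹.

Now fold in the asked time. Call u = 2.58 the bend number, the asked time counted in lifetimes 1/L. By this estimate the amber flask is past the straight part at the asked time. But is one number enough? No: the same u has two ends. Equal constants give v·t·exp(−u/2) = 23.3 %; no over-reaction gives (v/L)(1 − exp(−u)) = 30.3 %. I commit to target between these. Intermediate B, squared up from its reading at 8.00 min, gives 24.4 % before any bend, so expect less.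

The forecast says 32 % target (27 % to 37 %), above my upper end, and 15 % intermediate B (8 % to 24 %): “The data cannot separate substrate loss from over-reaction.”

The amber flask holds 28.0 % target and 10.9 % intermediate B at 25.0 min, both inside the forecast's ranges, and target inside my two ends.

    substrate → target (k = 5.60 × 10⁻⁴ s⁻¹)
    substrate → intermediate A (k = 6.30 × 10⁻⁴ s⁻¹)
    intermediate A ⇌ intermediate B (K = 0.660, k = 4.50 × 10⁻⁴ s⁻¹)
    target → over-reaction product (k = 3.60 × 10⁻⁴ s⁻¹)

Beside them the amber flask holds 11.2 % over-reaction product. Carry the bend number to the neighbour flask read at 40 min: u becomes 4.12, the two ends are 17.2 % and 32.3 %, and that flask holds 24.6 % target.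

All runs come from a simulation with constants of no real substance, noise included.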